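Locants C1–C11 are those defined in the first section. Compounds 8–11 are drawn as one of the C3/C10 epimers that step 5 can give; the C10 epimers converge at 11 and the C3 epimers at 12.

## Analysis of the target

Compound 30 (CNP0277258.1) is a tricyclic C15 ketone that carries two unsaturated esters. Its carbons are numbered C1 (ketone), C2=C3 (alkene, methyl on C3), C4, C5, C11 and C10 (the cyclobutane, methyl on the quaternary C10), C6 (gem-dimethyl), C7 (3-methylbut-2-enoate), C8 (methylene) and C9 ((E)-2-methylbut-2-enoate). C1–C2–C3 bridges C4 and C11 to give a bicyclo[3.1.1]hept-3-en-2-one, and the chain C6–C7–C8–C9 ties the two one-carbon bridges C5 and C10 together beneath the cyclobutane, which creates a seven-membered ring. Of the six stereocentres, C4, C5, C10 and C11 are locked together by the cage: the chain can only join the substituents of C5 and C10 that point away from the enone bridge, so H on C5 and CH3 on C10 face that bridge, and the four centres amount to one element, the sense of the cage (4R,5S,10R,11R). C7 and C9 (both R, oxygens trans on the seven-membered ring) are independent, and because the four-carbon bridge lies in a local mirror plane through C5 and C10 that only the remote enone bridge breaks, the cage cannot be expected to control them. Sensitive groups are the two α,β-unsaturated esters on hindered carbinols, the enone, and the cyclobutane with a ketone β to C5: an oxyanion on C5 can open the four-membered ring by retro-aldol cleavage. The difficulty lies in the strain of the doubly bridged cyclobutane, in the quaternary carbons C6 and C10 that flank it, and in fixing the cage sense from an achiral precursor. The strategy rests on the plane through C5 and C10: once the C1–C2–C3 bridge is removed, C4 and C11 are the equivalent α and α′ carbons of a cyclobutanone whose carbonyl carbon is C5 and whose far carbon is C10.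

## Retrosynthetic reasoning

The last bonds cut are the two acyl–oxygen bonds: 30 goes back to alcohol 28 and acid chloride 29, and 27 to alcohol 25 and acid chloride 26. The unsaturated esters are the most fragile groups and belong at the end. O7 and O9 sit in near-identical surroundings, so they must be told apart by the way they are made. In 25 the C9 oxygen is already an acetate and the C7 hydroxyl is free, which fixes the order: acylate O7, free O9, acylate O9.

25 is traced to β-hydroxy ketone 24 by removing the C7–H bond together with the acetyl group. Both come from one Evans–Tishchenko event, so C7 is derived from C9 by internal hydride delivery (anti), no external hydride that could touch the enone is needed, and the two oxygens are differentiated at no cost.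

The C9–O bond of 24 is cut to give enone 22. This puts the first remote stereocentre on an sp2 carbon whose two faces are related by the local mirror plane of the seven-membered ring. The forward reaction therefore has to be catalyst-controlled, and a conjugate borylation followed by oxidation is chosen.

22 is taken back to β-methoxy ketone 21 (the elements of methanol across C8=C9) and then to oxalate 20 (an oxygen on C5). The methoxy group is what remains of the radical acceptor, and the C5 oxygen is what remains of the carbonyl through which C6 was attached. It can be removed as a radical only after the ring exists, because only then is C5 unable to invert.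

The C9–C10 bond of 20 is cut, which opens the seven-membered ring and leads to 19. C10 is quaternary and buried, so a radical is the natural choice. In 19 it is stored as an exocyclic alkene: hydrogen-atom transfer to the methylene generates the radical and restores the methyl group in one event. The forward reaction is a 7-endo addition to the β-carbon of a β-methoxy enone.

19 is cut at C5–C6 into cage ketone 12 and vinylogous ester 15, the forward reaction being an aldol addition with capture of the alkoxide. Here the trigonal C10 is essential. A substituent on C10 would point straight into the face of the C5 carbonyl from which C6 must arrive, and the other face lies under the C1–C2–C3 bridge. With C10 trigonal the lower face is free and the addition gives the C5 configuration that the ring closure needs.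

12 is simplified by functional-group changes: the C2=C3 bond is removed (11), the methylidene is traced to a carboxylic acid and a methyl group on C10 (10), and the acid to its benzyl ester (9). A benzyl ester is chosen because the non-enolisable β-diketone would not survive saponification. The C10 substituents of 9 are those of a simple cyclobutanone building block.

In 9 the bonds C3–C4 and C1–C11 are cut together, which removes the three-carbon bridge and leaves enamine 6 and acid chloride 7. Nowhere else can two cuts return the molecule to a symmetric four-membered ketone, and the forward reaction makes two bonds, one ring and the cage sense at once. Analysis of the facial control shows that the auxiliary fixes the face of attack, and that this alone fixes the bridgeheads. Which methylene reacts first only decides whether CH3 or the ester on C10 lies under the bridge. Both outcomes have the same bridgeheads, and the C10 centre is erased at 11.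

6 comes from ketone 4 and amine 5; 4 from commercial 1 by ketal protection (2), methylation of the ester enolate (3) and hydrolysis. 15 is made from ketone 13 by formylation and O-methylation.

## Alternatives that were turned down

Alternative 1: The C10–C11 bond is first exchanged for a C10–C1 bond (retro-semipinacol), which turns the bicyclo[3.1.1]heptanone into a 1-oxygenated norbornene, and the norbornene is then opened by a retro-Diels–Alder cut of C4–C5 and C1–C11. In the forward step precursor A1, a 1-silyloxycyclopentadiene whose saturated carbon is C10, adds to the (E)-alkenylboronate C5=C11 that hangs from C10 through C9–C6. This gives norbornene A2 and the seven-membered ring at once. Oxidation of the boronate, activation of the endo oxygen and a 1,2-shift of C10 from C1 to C11 would then give the cyclobutane and the C1 ketone.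
- For it: C7 and C9 are made in the open chain, where stereocontrol is routine, and they sit on the tether, so they can steer the cycloaddition. This is a real advantage over the chosen route, which needs a chiral catalyst late to set C9. Two bonds and two rings form in a well-established reaction class.
- Against it: A1 needs a stereodefined quaternary C10 inside a cyclopentadiene differentiated at its two ends, the alkenylboronate is a weak dienophile, and the final shift converts a norbornane into a more strained pinane. C10 must migrate in preference to the vinyl carbon C2 and to simple ionisation. Four different protecting groups travel through the sequence.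
- Comparison: the chosen route gives up early control of C7 and C9 but takes the cyclobutane from a commercial ring and never drives a skeleton uphill.

Alternative 2: C5–C11 and C4–C10 are cut together, opening the cyclobutanone to a ketene and an alkene. In the forward step a tertiary amine base converts dienoyl chloride A3 into a vinylketene (C5=C4 conjugated with C3=CH2), which adds across the alkene C11=C10 in the crossed sense to give cyclobutanone A4 together with the six-membered ring.
- For it: this is the long-known way to chrysanthenone-type ketones, so the ring-forming step has closer precedent than the one chosen here. C9 is present beforehand, C10 forms stereospecifically from the alkene geometry with C9 on the side of C5, and the C5 carbonyl is in place.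
- Against it: the cage sense has to be relayed from the single allylic centre C9, C1 is a methylene that must be oxidised later, and the exocyclic alkene must be moved into the ring. Most seriously, the C9 branch lies in the path to the lower face of the C5 carbonyl, so C6 cannot be introduced from outside. The seven-membered ring would have to be closed by forming C5–C6 between a quaternary carbon and a shielded ketone.
- Comparison: the chosen route keeps C10 trigonal while C6 is attached, brings C1 in at the ketone level and fixes the cage sense with a recoverable auxiliary.

Alternative 3: C10–C11 and C3–C4 are cut, separating a diene from a seven-membered enone; the cyclobutane bond C5–C11 is left for later. In the forward step, under an alkylaluminium chloride, silyloxydiene A5 adds to the β-methyl cycloheptenone A6 with the regiochemistry set by the silyloxy group, giving the cis-fused bicycle A7 with the quaternary C10.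
- For it: the route is convergent, the seven-membered ring with its gem-dimethyl group and C7 is prepared separately, and C7 can bias the dienophile face. In convergence and in the early placement of C7 it is stronger than the chosen route.
- Against it: a β,β-disubstituted enone next to a quaternary carbon is a poor dienophile, and the silyl enol ether of A7 points away from C11 and must be transposed. The cyclobutane must finally be closed by joining C11 to C5, a neopentyl secondary carbon, in a strain-building four-membered ring closure at the end of the synthesis. C9 still has to be reduced with control.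
- Comparison: the chosen route starts from the four-membered ring and builds the less strained rings around it, so the strain is paid for at the outset.

Key step: step 5

Remark: the sense of induction of amine 5 in step 5 and of the copper ligand in step 14 is predicted from the usual facial models. Should either prove reversed, the mirror-image reagent is used.

## Route

Step 1
Reactants: 1 benzyl 3-oxocyclobutane-1-carboxylate
Product: 2 benzyl 3,3-dimethoxycyclobutane-1-carboxylate
Conditions: HC(OMe)3, TsOH·H2O (cat.), CH2Cl2, 25 °C
Reagents that add atoms: trimethyl orthoformate, COC(OC)OC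
Why: Acid-catalysed ketalisation with the orthoester as water scavenger; the ketone must be masked before the ester enolate is made, and the benzyl ester is stable to catalytic acid at room temperature.

Step 2
Reactants: 2 benzyl 3,3-dimethoxycyclobutane-1-carboxylate
Product: 3 benzyl 3,3-dimethoxy-1-methylcyclobutane-1-carboxylate
Conditions: LDA, THF, −78 °C; MeI, −78 → 0 °C
Reagents that add atoms: iodomethane, CI
Why: Ester enolate alkylation; with the ketone masked the only acidic proton is the one on C10, and the new quaternary carbon is not stereogenic because the ring is symmetric.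

Step 3
Reactants: 3 benzyl 3,3-dimethoxy-1-methylcyclobutane-1-carboxylate
Product: 4 benzyl 1-methyl-3-oxocyclobutane-1-carboxylate
Conditions: 1 M HCl, acetone, 25 °C
Reagents that add atoms: water, O
Why: Hydrolysis of a dimethyl ketal under mild aqueous acid, which leaves the benzyl ester intact.

Step 4
Reactants: 4 benzyl 1-methyl-3-oxocyclobutane-1-carboxylate; 5 (2R,5R)-2,5-dimethylpyrrolidine
Product: 6 benzyl 3-[(2R,5R)-2,5-dimethylpyrrolidin-1-yl]-1-methylcyclobut-2-ene-1-carboxylate (both double-bond regioisomers)
Conditions: TiCl4 (0.55 equiv), Et3N (3 equiv), CH2Cl2, 0 → 25 °C; filtered under argon, used crude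
Reagents that add atoms: none
Why: TiCl4-mediated enamine condensation, the dehydrating variant suited to a hindered secondary amine and a strained ketone; the two regioisomers are diastereomers and both are used, since step 5 gives the same bridgeheads from either.

Step 5
Reactants: 6 benzyl 3-[(2R,5R)-2,5-dimethylpyrrolidin-1-yl]-1-methylcyclobut-2-ene-1-carboxylate; 7 (E)-but-2-enoyl chloride
Product: 9 benzyl (1R,4R,5R,7R)-4,7-dimethyl-2,6-dioxobicyclo[3.1.1]heptane-7-carboxylate, via bicyclic iminium chloride 8 (not isolated)
Conditions: 7 (1.05 equiv), MeCN, −20 → 60 °C; then H2O, THF, 25 °C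
Reagents that add atoms: water, O
Why: Proposed new method: C4 of enamine 6 attacks the β-carbon of 7 (directly, or after N-acylation and a 3-aza-Cope shift, which gives the same C3–C4 bond), the iminium so formed loses the C11 proton to give the less substituted enamine, and this enamine is C-acylated by the C1 acyl chloride or ketene to give iminium chloride 8, which has only bridgehead α-carbons, cannot react further and is hydrolysed to 9. The closest known reaction type is the α,α′-annulation of cyclopentanone and cyclohexanone enamines with acryloyl or crotonoyl chloride to bicyclo[3.2.1]octane- and bicyclo[3.3.1]nonanediones; new here are the four-membered ketone and the chiral amine. The ring C1–C2–C3–C4–C5–C11 closes by a 6-(enolendo)-exo-trig acylation, and because the tether can reach C11 only on the face that already carries C3 the bridge is necessarily cis. C4 and C11 are set by the auxiliary: the methyl group on the pyrrolidine carbon syn to the enamine carbon stands perpendicular to the enamine plane to avoid allylic strain and blocks one face, and with the (2R,5R) amine the open face is the one that leads to the bridgeheads of 30, whichever methylene carries the double bond. The two enamine regioisomers thus give the same bridgeheads and differ only in whether CH3 or CO2Bn on C10 lies under the new bridge; that centre and C3 (fixed by the orientation of the crotonoyl methyl in the first bond formation) are erased in steps 7 and 8. The step needs conjugate attack at carbon to win over direct C-acylation, N-acylation without rearrangement and [2+2] addition of a vinylketene; the hindered nitrogen and the absence of a tertiary amine base serve this. That strained cyclobutanone enamines form and react at carbon is known from amine-catalysed aldol and Michael reactions of 3-substituted cyclobutanones.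

Step 6
Reactants: 9 benzyl (1R,4R,5R,7R)-4,7-dimethyl-2,6-dioxobicyclo[3.1.1]heptane-7-carboxylate
Product: 10 (1R,4R,5R,7R)-4,7-dimethyl-2,6-dioxobicyclo[3.1.1]heptane-7-carboxylic acid
Conditions: H2 (1 atm), Pd/C, EtOAc, 25 °C
Reagents that add atoms: none
Why: Hydrogenolysis of the benzyl ester under neutral conditions; hydroxide is avoided because the non-enolisable β-diketone would suffer retro-Claisen cleavage at C5, and no alkene is present yet.

Step 7
Reactants: 10 (1R,4R,5R,7R)-4,7-dimethyl-2,6-dioxobicyclo[3.1.1]heptane-7-carboxylic acid
Product: 11 (1R,4R,5R)-4-methyl-7-methylidenebicyclo[3.1.1]heptane-2,6-dione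
Conditions: 9-mesitylacridine (10 mol%), Co(dmgH)2(py)Cl (5 mol%), CH2Cl2, 400 nm LEDs, 25 °C
Reagents that add atoms: none
Why: Photochemical dehydrodecarboxylation (acridine-mediated decarboxylation, cobaloxime hydrogen abstraction); the tertiary C10 radical can lose hydrogen only from its methyl group because both ring neighbours are bridgeheads, so both C10 epimers give the same exocyclic alkene. This removes the substituent that would otherwise sit under C5 and block the face needed in step 10.

Step 8
Reactants: 11 (1R,4R,5R)-4-methyl-7-methylidenebicyclo[3.1.1]heptane-2,6-dione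
Product: 12 (1R,5R)-4-methyl-7-methylidenebicyclo[3.1.1]hept-3-ene-2,6-dione
Conditions: IBX, 4-methoxypyridine N-oxide, DMSO, 25 °C
Reagents that add atoms: none
Why: IBX dehydrogenation of a ketone through its enol; C1 can enolise only towards C2 (C11 is a bridgehead) and both C3 epimers give the one trisubstituted enone.

Step 9
Reactants: 13 3-methylbutan-2-one
Product: 15 (E)-1-methoxy-4-methylpent-1-en-3-one, via sodium enolate 14 (not isolated)
Conditions: HCO2Me, NaOMe, Et2O, 0 → 25 °C; then Me2SO4, DMF, 0 → 25 °C
Reagents that add atoms: methyl formate, COC=O; dimethyl sulfate, COS(=O)(=O)OC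
Why: Crossed Claisen formylation at the methyl group of the ketone (the only site that leads to a stable enolate), then O-methylation of the sodium enolate by a hard electrophile to the (E)-β-methoxy enone.

Step 10
Reactants: 12 (1R,5R)-4-methyl-7-methylidenebicyclo[3.1.1]hept-3-ene-2,6-dione; 15 (E)-1-methoxy-4-methylpent-1-en-3-one
Product: 19 methyl 6-[(E)-5-methoxy-2-methyl-3-oxopent-4-en-2-yl]-4-methyl-7-methylidene-2-oxobicyclo[3.1.1]hept-3-en-6-yl oxalate (O on C5 syn to the enone bridge; cage as in 12), via lithium enolate 16 (not isolated), via chlorozinc enolate 17 (not isolated), via chlorozinc aldolate 18 (not isolated)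
Conditions: 15, LDA, THF, −78 °C; ZnCl2, −78 °C; 12, −78 → −40 °C; then ClCOCO2Me, −78 → 0 °C
Reagents that add atoms: methyl chlorooxoacetate, COC(=O)C(Cl)=O
Why: Directed aldol addition of a zinc enolate (Reformatsky-type reactivity) to a cyclobutanone with O-acylation of the aldolate: LDA removes the only enolisable proton of 15 (the α′ methine), and the strained C5 carbonyl is far more electrophilic than the conjugated C1 carbonyl. Attack comes from the face turned towards the trigonal C10 because the other face lies under the C1–C2–C3 bridge, which places C6 anti and the oxygen syn to that bridge. Zinc keeps the aldolate covalent enough to resist retro-aldol opening of the cyclobutane towards C1 until it is capped as the oxalate.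

Step 11
Reactants: 19 methyl 6-[(E)-5-methoxy-2-methyl-3-oxopent-4-en-2-yl]-4-methyl-7-methylidene-2-oxobicyclo[3.1.1]hept-3-en-6-yl oxalate
Product: 20 methyl 9-methoxy-3,6,6,10-tetramethyl-1,7-dioxotricyclo-undec-2-en-5-yl oxalate (analysis locants; C9 epimers; CH3 on C10 and O on C5 syn to the enone bridge)
Conditions: Fe(acac)3 (30 mol%), PhSiH3, MeOH/THF, 60 °C, 0.01 M
Reagents that add atoms: none
Why: Hydrogen-atom-transfer radical conjugate addition: the iron hydride formed from Fe(acac)3 and PhSiH3 gives H to the unhindered 1,1-disubstituted alkene, which restores the C10 methyl and leaves a tertiary cyclobutyl radical. Its only reachable acceptor is C9 of the tethered β-methoxy enone, and 7-endo attack there (6-exo attack at C8 would be contra-polar) closes the ring from the face of C10 that looks at C5, so the methyl ends up syn to the enone bridge. C9 forms as both epimers, which is harmless because the methoxy group is expelled in step 13.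

Step 12
Reactants: 20 methyl 9-methoxy-3,6,6,10-tetramethyl-1,7-dioxotricyclo-undec-2-en-5-yl oxalate
Product: 21 9-methoxy-3,6,6,10-tetramethyltricyclo-undec-2-ene-1,7-dione (analysis locants; C9 epimers; H on C5 syn to the enone bridge)
Conditions: Bu3SnH, AIBN, PhMe, 110 °C
Reagents that add atoms: none
Why: Oxalate variant of the Barton–McCombie deoxygenation, the standard way to remove a tertiary hydroxyl; elimination is impossible because every β-carbon is a bridgehead or quaternary. The bridgehead C5 radical is held pyramidal by the new ring and can take hydrogen only on its outer face, so C5–O is replaced by C5–H with retention.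

Step 13
Reactants: 21 9-methoxy-3,6,6,10-tetramethyltricyclo-undec-2-ene-1,7-dione
Product: 22 3,6,6,10-tetramethyltricyclo-undeca-2,8-diene-1,7-dione (analysis locants; cage as in 30)
Conditions: DBU, PhMe, 60 °C
Reagents that add atoms: none
Why: E1cB elimination of methanol from a β-alkoxy ketone; C7 can enolise only towards C8, and both C9 epimers give the same enone.

Step 14
Reactants: 22 3,6,6,10-tetramethyltricyclo-undeca-2,8-diene-1,7-dione
Product: 24 (9R)-9-hydroxy-3,6,6,10-tetramethyltricyclo-undec-2-ene-1,7-dione (analysis locants), via C9 pinacolboronate 23 (not isolated)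
Conditions: CuCl (5 mol%), (R,R)-2,3-bis(tert-butylmethylphosphino)quinoxaline or its enantiomer (6 mol%), NaOtBu (10 mol%), B2pin2, MeOH, THF, 25 °C; then NaBO3·4H2O, THF/H2O, 25 °C
Reagents that add atoms: bis(pinacolato)diboron, CC1(C)OB(OC1(C)C)B2OC(C)(C)C(C)(C)O2 (boron of 23); sodium perborate, [Na+].[O-]OB=O (oxygen of 24)
Why: Copper-catalysed enantioselective conjugate borylation of a cyclic enone, then oxidation of the C–B bond with retention; the two faces of C8=C9 are related by the local mirror plane of the seven-membered ring, so the chiral diphosphine decides the face, and the ligand enantiomer is chosen to deliver boron to the Re face of C9 (the side of C11). The β-monosubstituted cycloheptenone should react before the β,β-disubstituted enone of the bridge.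

Step 15
Reactants: 24 (9R)-9-hydroxy-3,6,6,10-tetramethyltricyclo-undec-2-ene-1,7-dione
Product: 25 (7R,9R)-7-hydroxy-3,6,6,10-tetramethyl-1-oxotricyclo-undec-2-en-9-yl acetate (analysis locants)
Conditions: SmI2 (30 mol%), CH3CHO (excess), THF, −10 °C
Reagents that add atoms: acetaldehyde, CC=O
Why: Evans–Tishchenko reduction: the samarium-bound hemiacetal on the C9 oxygen delivers hydride to C7 through a six-membered transition state on the face of that oxygen, which gives the 7,9-anti (trans) diol as its C9 monoacetate. The two hydroxyls are thus set and differentiated in one step, and only a β-hydroxy ketone reacts, so the C1 enone is untouched.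

Step 16
Reactants: 25 (7R,9R)-7-hydroxy-3,6,6,10-tetramethyl-1-oxotricyclo-undec-2-en-9-yl acetate; 26 3-methylbut-2-enoyl chloride
Product: 27 (7R,9R)-9-acetoxy-3,6,6,10-tetramethyl-1-oxotricyclo-undec-2-en-7-yl 3-methylbut-2-enoate (analysis locants)
Conditions: pyridine, DMAP (cat.), CH2Cl2, 0 → 40 °C
Reagents that add atoms: none
Why: DMAP-catalysed acylation of the free C7 alcohol; pyridine in place of a trialkylamine limits deconjugation of the acid chloride through its vinylketene.

Step 17
Reactants: 27 (7R,9R)-9-acetoxy-3,6,6,10-tetramethyl-1-oxotricyclo-undec-2-en-7-yl 3-methylbut-2-enoate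
Product: 28 (7R,9R)-9-hydroxy-3,6,6,10-tetramethyl-1-oxotricyclo-undec-2-en-7-yl 3-methylbut-2-enoate (analysis locants)
Conditions: K2CO3 (cat.), MeOH, 0 °C
Reagents that add atoms: none
Why: Chemoselective methanolysis: an acetate is cleaved much faster than a β,β-disubstituted acrylate, whose carbonyl is deactivated by conjugation; low temperature and catalytic carbonate keep acyl migration in check.

Step 18
Reactants: 28 (7R,9R)-9-hydroxy-3,6,6,10-tetramethyl-1-oxotricyclo-undec-2-en-7-yl 3-methylbut-2-enoate; 29 (E)-2-methylbut-2-enoyl chloride
Product: 30 CNP0277258.1 (analysis locants 4R,5S,7R,9R,10R,11R; systematic: (1R,2R,3R,5R,7S,8R)-2,6,6,9-tetramethyl-5-[(3-methylbut-2-enoyl)oxy]-11-oxotricyclo[5.4.0.0^{2,8}]undec-9-en-3-yl (E)-2-methylbut-2-enoate)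
Conditions: pyridine, DMAP, ClCH2CH2Cl, 25 → 60 °C
Reagents that add atoms: none
Why: DMAP-catalysed acylation of the hindered C9 alcohol; the (E)-geometry of the 2-methylbut-2-enoyl group is the thermodynamically stable one and is not at risk.

## Compound list

1 | benzyl 3-oxocyclobutane-1-carboxylate | O=C(OCc1ccccc1)C1CC(=O)C1 | starting material
2 | benzyl 3,3-dimethoxycyclobutane-1-carboxylate | COC1(OC)CC(C1)C(=O)OCc1ccccc1 | intermediate
3 | benzyl 3,3-dimethoxy-1-methylcyclobutane-1-carboxylate | COC1(OC)CC(C)(C1)C(=O)OCc1ccccc1 | intermediate
4 | benzyl 1-methyl-3-oxocyclobutane-1-carboxylate | CC1(CC(=O)C1)C(=O)OCc1ccccc1 | intermediate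
5 | (2R,5R)-2,5-dimethylpyrrolidine | C[C@@H]1CC[C@@H](C)N1 | starting material
6 | benzyl 3-[(2R,5R)-2,5-dimethylpyrrolidin-1-yl]-1-methylcyclobut-2-ene-1-carboxylate (both double-bond regioisomers) | C[C@@H]1CC[C@@H](C)N1C3=CC(C)(C(=O)OCc2ccccc2)C3 | intermediate
7 | (E)-but-2-enoyl chloride | C/C=C/C(Cl)=O | starting material
8 | iminium chloride of 9 with amine 5 at C5 (cage as in 9) | O=C(OCc1ccccc1)[C@@]1(C)[C@@H]2C(=O)C[C@@H](C)[C@H]1C2=[N+]3[C@H](C)CC[C@H]3C.[Cl-] | intermediate
9 | benzyl (1R,4R,5R,7R)-4,7-dimethyl-2,6-dioxobicyclo[3.1.1]heptane-7-carboxylate | O=C(OCc1ccccc1)[C@@]1(C)[C@@H]2C(=O)C[C@@H](C)[C@H]1C2=O | intermediate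
10 | (1R,4R,5R,7R)-4,7-dimethyl-2,6-dioxobicyclo[3.1.1]heptane-7-carboxylic acid | OC(=O)[C@@]1(C)[C@@H]2C(=O)C[C@@H](C)[C@H]1C2=O | intermediate
11 | (1R,4R,5R)-4-methyl-7-methylidenebicyclo[3.1.1]heptane-2,6-dione | C=C1[C@@H]2C(=O)C[C@@H](C)[C@H]1C2=O | intermediate
12 | (1R,5R)-4-methyl-7-methylidenebicyclo[3.1.1]hept-3-ene-2,6-dione | C=C1[C@@H]2C(=O)C=C(C)[C@H]1C2=O | intermediate
13 | 3-methylbutan-2-one | CC(C)C(C)=O | starting material
14 | sodium (E)-4-methyl-3-oxopent-1-en-1-olate | [Na+].[O-]/C=C/C(=O)C(C)C | intermediate
15 | (E)-1-methoxy-4-methylpent-1-en-3-one | CO/C=C/C(=O)C(C)C | intermediate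
16 | lithium (E)-1-methoxy-4-methylpenta-1,3-dien-3-olate | [Li+].CO/C=C/C([O-])=C(C)C | intermediate
17 | chlorozinc (E)-1-methoxy-4-methylpenta-1,3-dien-3-olate | CO/C=C/C(O[Zn]Cl)=C(C)C | intermediate
18 | chlorozinc aldolate of 12 and 15 (O on C5 syn to the enone bridge) | C=C1[C@@H]2C(=O)C=C(C)[C@H]1[C@]2(O[Zn]Cl)C(C)(C)C(=O)/C=C/OC | intermediate
19 | methyl 6-[(E)-5-methoxy-2-methyl-3-oxopent-4-en-2-yl]-4-methyl-7-methylidene-2-oxobicyclo[3.1.1]hept-3-en-6-yl oxalate | C=C1[C@@H]2C(=O)C=C(C)[C@H]1[C@]2(OC(=O)C(=O)OC)C(C)(C)C(=O)/C=C/OC | intermediate
20 | methyl 9-methoxy-3,6,6,10-tetramethyl-1,7-dioxotricyclo-undec-2-en-5-yl oxalate (analysis locants; C9 epimers) | COC1CC(=O)C(C)(C)[C@]2(OC(=O)C(=O)OC)[C@H]3C(=O)C=C(C)[C@@H]2[C@]31C | intermediate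
21 | 9-methoxy-3,6,6,10-tetramethyltricyclo-undec-2-ene-1,7-dione (analysis locants; C9 epimers) | COC1CC(=O)C(C)(C)[C@@H]2[C@H]3C(=O)C=C(C)[C@@H]2[C@]31C | intermediate
22 | 3,6,6,10-tetramethyltricyclo-undeca-2,8-diene-1,7-dione (analysis locants) | C1=CC(=O)C(C)(C)[C@@H]2[C@H]3C(=O)C=C(C)[C@@H]2[C@]31C | intermediate
23 | (9R)-9-(pinacolboryl)-3,6,6,10-tetramethyltricyclo-undec-2-ene-1,7-dione (analysis locants) | CC1(C)OB(OC1(C)C)[C@@H]4CC(=O)C(C)(C)[C@@H]2[C@H]3C(=O)C=C(C)[C@@H]2[C@]34C | intermediate
24 | (9R)-9-hydroxy-3,6,6,10-tetramethyltricyclo-undec-2-ene-1,7-dione (analysis locants) | O[C@@H]1CC(=O)C(C)(C)[C@@H]2[C@H]3C(=O)C=C(C)[C@@H]2[C@]31C | intermediate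
25 | (7R,9R)-7-hydroxy-3,6,6,10-tetramethyl-1-oxotricyclo-undec-2-en-9-yl acetate (analysis locants) | CC(=O)O[C@@H]1C[C@@H](O)C(C)(C)[C@@H]2[C@H]3C(=O)C=C(C)[C@@H]2[C@]31C | intermediate
26 | 3-methylbut-2-enoyl chloride | CC(C)=CC(Cl)=O | starting material
27 | (7R,9R)-9-acetoxy-3,6,6,10-tetramethyl-1-oxotricyclo-undec-2-en-7-yl 3-methylbut-2-enoate (analysis locants) | CC(=O)O[C@@H]1C[C@@H](OC(=O)C=C(C)C)C(C)(C)[C@@H]2[C@H]3C(=O)C=C(C)[C@@H]2[C@]31C | intermediate
28 | (7R,9R)-9-hydroxy-3,6,6,10-tetramethyl-1-oxotricyclo-undec-2-en-7-yl 3-methylbut-2-enoate (analysis locants) | O[C@@H]1C[C@@H](OC(=O)C=C(C)C)C(C)(C)[C@@H]2[C@H]3C(=O)C=C(C)[C@@H]2[C@]31C | intermediate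
29 | (E)-2-methylbut-2-enoyl chloride | C/C=C(\C)C(Cl)=O | starting material
30 | CNP0277258.1 | C/C=C(\C)C(=O)O[C@@H]1C[C@@H](OC(=O)C=C(C)C)C(C)(C)[C@@H]2[C@H]3C(=O)C=C(C)[C@@H]2[C@]31C | target

## Step count and least certain steps

Total: 18 steps. Longest linear sequence: 17 steps (steps 1–8 and 10–18); step 9 is a one-step side branch.

**Step 5 (key step).** Most likely failure: the strained cyclobutene enamine reacts by direct C-acylation or by [2+2] addition of a vinylketene formed from 7, or the second bond does not close because it builds the bicyclo[3.1.1] strain. Hydrolysis of the shielded iminium may also be slow. Fallback: from 6, the two bonds are made in separate known operations. Addition of 6 to (E)-but-2-enal (enamine conjugate addition through the aminodihydropyran) and mild acid hydrolysis give benzyl 1-methyl-3-oxo-2-(4-oxobutan-2-yl)cyclobutane-1-carboxylate F1, with the same auxiliary controlling the face at C4. An amine-catalysed intramolecular aldol addition of C11 to the aldehyde gives benzyl 2-hydroxy-4,7-dimethyl-6-oxobicyclo[3.1.1]heptane-7-carboxylate F2. Dess–Martin oxidation of the C1 alcohol rejoins the route at 9.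

**Step 10.** Most likely failure: fragmentation of the C5 alkoxide towards the C1 enolate (retro-aldol opening of the cyclobutane) before it is capped, or partial attack from the bridge face. Fallback: from 11, the C1 carbonyl is masked before C5 is touched. Soft enolisation (TBSOTf, Et3N) gives 2-(tert-butyldimethylsilyloxy)-4-methyl-7-methylidenebicyclo[3.1.1]hept-2-en-6-one F3, which has no carbonyl β to C5. The same zinc aldol and oxalate capping give the silyl enol ether oxalate F4, and Saegusa–Ito oxidation with Pd(OAc)2 (for the C3 epimer drawn, whose C3–H lies on the open face) unveils the enone and rejoins the route at 19.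

**Step 11.** Most likely failure: reduction of the C10 radical (net hydrogenation of the methylidene) before the 7-endo closure, because a β-alkoxy enone is a sluggish acceptor and the ring is seven-membered.

**Step 14.** Most likely failure: poor facial selectivity at the neopentyl β-carbon C9, or competing borylation of the bridge enone at C3. Fallback: from 22, catalyst control is replaced by separation and recycling. Borylation with an achiral diphosphine–CuCl catalyst and oxidation give 24 together with its C9 epimer, the (9S)-hydroxy ketone F5. The two are diastereomers and are separated by chromatography. F5 is returned to 22 by mesylation and elimination (MsCl, Et3N), and 24 continues.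

**Step 15.** Most likely failure: slow hydride transfer in the hindered ring, or migration of the acetyl group from O9 to O7, which would blur the differentiation. Fallback: from 24, Evans–Saksena reduction with Me4NBH(OAc)3 gives the anti diol F6 by the same internal delivery. The C9 hydroxyl (next to the tied-back cyclobutane carbon) is less hindered than the C7 hydroxyl (next to the gem-dimethyl carbon), so limiting (E)-2-methylbut-2-enoic anhydride with DMAP at low temperature gives the C9 mono-ester F7. Acylation of F7 with 26 rejoins the route at 30.

## Further compounds

F1 | step 5 | benzyl 1-methyl-3-oxo-2-(4-oxobutan-2-yl)cyclobutane-1-carboxylate | O=C(OCc1ccccc1)[C@@]1(C)CC(=O)[C@@H]1[C@H](C)CC=O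
F2 | step 5 | benzyl 2-hydroxy-4,7-dimethyl-6-oxobicyclo[3.1.1]heptane-7-carboxylate | O=C(OCc1ccccc1)[C@@]1(C)[C@@H]2C(O)C[C@@H](C)[C@H]1C2=O
F3 | step 10 | 2-(tert-butyldimethylsilyloxy)-4-methyl-7-methylidenebicyclo[3.1.1]hept-2-en-6-one | C=C1[C@@H]2C(O[Si](C)(C)C(C)(C)C)=C[C@@H](C)[C@H]1C2=O
F4 | step 10 | methyl 2-(tert-butyldimethylsilyloxy)-6-[(E)-5-methoxy-2-methyl-3-oxopent-4-en-2-yl]-4-methyl-7-methylidenebicyclo[3.1.1]hept-2-en-6-yl oxalate | C=C1[C@@H]2C(O[Si](C)(C)C(C)(C)C)=C[C@@H](C)[C@H]1[C@]2(OC(=O)C(=O)OC)C(C)(C)C(=O)/C=C/OC
F5 | step 14 | (9S)-9-hydroxy-3,6,6,10-tetramethyltricyclo-undec-2-ene-1,7-dione (analysis locants) | O[C@H]1CC(=O)C(C)(C)[C@@H]2[C@H]3C(=O)C=C(C)[C@@H]2[C@]31C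
F6 | step 15 | (7R,9R)-7,9-dihydroxy-3,6,6,10-tetramethyltricyclo-undec-2-en-1-one (analysis locants) | O[C@@H]1C[C@@H](O)C(C)(C)[C@@H]2[C@H]3C(=O)C=C(C)[C@@H]2[C@]31C
F7 | step 15 | (7R,9R)-7-hydroxy-3,6,6,10-tetramethyl-1-oxotricyclo-undec-2-en-9-yl (E)-2-methylbut-2-enoate (analysis locants) | C/C=C(\C)C(=O)O[C@@H]1C[C@@H](O)C(C)(C)[C@@H]2[C@H]3C(=O)C=C(C)[C@@H]2[C@]31C
A1 | alternative 1 | 5-substituted 3,5-dimethyl-1-(triethylsilyloxy)cyclopenta-1,3-diene carrying the PMB- and TBS-protected chain that ends in an (E)-alkenyl pinacolboronate | COc1ccc(CO[C@H](C[C@@H](O[Si](C)(C)C(C)(C)C)C(C)(C)/C=C/B2OC(C)(C)C(C)(C)O2)[C@@]3(C)C(O[Si](CC)(CC)CC)=CC(C)=C3)cc1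
A2 | alternative 1 | tricyclic 1-(triethylsilyloxy)norbornene with an endo pinacolboronate at C11 | COc1ccc(CO[C@@H]2C[C@@H](O[Si](C)(C)C(C)(C)C)C(C)(C)[C@@H]3[C@@H](B4OC(C)(C)C(C)(C)O4)[C@@]5(O[Si](CC)(CC)CC)C=C(C)[C@@H]3[C@@]25C)cc1
A3 | alternative 2 | (2E,6E)-8-(tert-butyldimethylsilyloxy)-3,7-dimethyldeca-2,6,9-trienoyl chloride | C=C[C@@H](O[Si](C)(C)C(C)(C)C)/C(C)=C/CC/C(C)=C/C(Cl)=O
A4 | alternative 2 | 7-methyl-2-methylidene-7-[1-(tert-butyldimethylsilyloxy)prop-2-enyl]bicyclo[3.1.1]heptan-6-one | C=C[C@@H](O[Si](C)(C)C(C)(C)C)[C@@]1(C)[C@@H]2CCC(=C)[C@H]1C2=O
A5 | alternative 3 | (E)-2-(tert-butyldimethylsilyloxy)penta-1,3-diene | C=C(O[Si](C)(C)C(C)(C)C)/C=C/C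
A6 | alternative 3 | 10-(tert-butyldimethylsilyloxy)-6,9,9-trimethyl-1,4-dioxaspiro[4.6]undec-6-en-8-one | CC1=CC(=O)C(C)(C)[C@H](O[Si](C)(C)C(C)(C)C)CC12OCCO2
A7 | alternative 3 | cis-fused bicyclo[5.4.0]undecene silyl enol ether with C5 ketone and C9 ketal | C12(OCCO2)C[C@@H](O[Si](C)(C)C(C)(C)C)C(C)(C)C(=O)[C@@H]3[C@H](C)C=C(O[Si](C)(C)C(C)(C)C)C[C@]13C
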